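Watch the protic impurity as you repeat this run, and read chain length from it as follows.

    free monomer + initiator → living end + monomer in chains (k1 = 0.0012 L mol⁻¹ min⁻¹)
    free monomer + living end → monomer in chains + living end, rate k2*[living end]*[free monomer] (k2 = 1.1 L mol⁻¹ min⁻¹)
    protic impurity + free monomer → quenched substrate (k3 = 0.013 L mol⁻¹ min⁻¹)

free monomer 0.38 M; protic impurity 0.0190 M; initiator 19 mM; time 15 h

- the average divides the monomer in chains by the number of chains begun, living and dead together
- run time (flask): 15 h

* whether the average number of monomer units in a chain (chains begun, living or dead) reaches 80 by 15 h (no / yes)
* average number of monomer units in a chain (chains begun, living or dead) at 15 h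

**Shared clock.** Follow one free monomer molecule: at each fork it meets initiator, a living end or protic impurity, and every step consumes free monomer. So take as clock the exposure E, the time integral of the free monomer concentration. While the initiator stays near its charge, chains begun grow in proportion to E and monomer in chains to E squared. Dividing gives a length of 1 plus the propagation constant times E over 2, whatever the time course. Impurity decays exponentially in E, so n, the natural logarithm of its charge over what is left, reads the clock. Length is then 1 + g·n, where g = 42.3 is the length gained per unit of n, half the selectivity factor of propagation over quenching.

**Two ways.** Allow the impurity its whole charge, which leaves M = 0.361 M of monomer for chains. Filling chains on this clock gives a time constant τ = 7.83 h, and by 15 h the filled fraction's root y, the hyperbolic tangent of time over τ, is 0.957, so n = 2.11. The first way, 1 + g·n, gives a length of 90.3. The second way divides M·y² by the chains begun and gives 98.3.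

**Which cheats.** The second way holds initiator at its charge while filling chains but lets it run down while counting them, so it reads above the first way. The first way holds initiator at its charge throughout, so its length above 1 needs a factor of 1 + z/6, with z the initiator's own exposure, 0.195. My reckoning is therefore 93.3, above 80, so yes.

**The forecast.** The forecast says yes and 98, a longer chain than my reckoning: "Monomer is nearly used up by then".

**The flask.** The flask gives yes, passing 80 at 8.75 h and standing at 95.8 at 15 h. At that time the initiator's half-life by step one is 12 d, far longer than the 3.0 h of free monomer by propagation, and 82 % of the initiator charge is left. At 1.50 h, with 64.8 % of the impurity left, g gives 19.4, and the flask stands at 19.5.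

(All constants belong to no real substance; the rest is arithmetic.)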